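Target leaves these flasks by two routes, and we compare them: its turn into isomer of the product involves no other concentration, while its reaction with starting material goes with [starting material].

common to all: partner 1.00 equiv (fed, over 30 s); time 30 s
- gamma: starting material 0.050 M; the fed solution adds 1.0 times the starting volume
- delta: starting material 0.10 M; the fed solution adds 1.0 times the starting volume
- beta: starting material 0.20 M; the fed solution adds 1.0 times the starting volume
- eta: starting material 0.40 M; the fed solution adds 1.0 times the starting volume

    starting material → intermediate (k1 = 0.0244 /s)
    partner + intermediate → target (k2 = 6.60 /M/s)
    starting material + target → side product (k3 = 3.64 /M/s)
    target ⇌ isomer of the product (K4 = 9.5, k4 = 0.235 /s)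

- share of target in all that became target or side product or isomer of the product for gamma, delta, beta, eta, in this order
- the shape of the row from first to last (rises all the way / falls all the way / falls, then rises / rises, then falls / hardly changes)

- percent here means starting material units held: one side product counts as two
- amounts are per litre of the starting volume; all of the dose is in the solution fed
- "hardly changes" means that all values lie within two and a half points (for a concentration: within two and a half percent of the largest)
- run time (gamma): 30 s

Both losses are first order in target, so at a given [starting material] the side step is pseudo-first-order in target, with constant 3.64 /M/s times [starting material]. Our side ratio for gamma is 0.774: that constant, taken as charged, over the forward constant of target to isomer of the product. Here are the four flasks: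

- gamma, 0.050 M: side step 0.182 /s, isomer step 0.235 /s, side ratio 0.774
- delta, 0.10 M: side step 0.364 /s, isomer step 0.235 /s, side ratio 1.55
- beta, 0.20 M: side step 0.728 /s, isomer step 0.235 /s, side ratio 3.10
- eta, 0.40 M: side step 1.46 /s, isomer step 0.235 /s, side ratio 6.20

Reading down, the isomer column stands still while the side column grows. Taken as charged, the side step in gamma is slower than the isomer step, but in delta it is already faster, and in eta it is faster still.

One side product counts as two units, so in percent the side ratio doubles: 1.55 for gamma and 12.4 for eta. These are figures as charged. [starting material] falls as it reacts and the feed dilutes it, so we expect the flasks to show less, by a similar factor in each.

Taken as charged and counting forward steps, the total drain on target rises from 0.417 /s in gamma to 1.69 /s in eta, so we commit to a falling row. Our reckoning stops there, with no figures for the row: how much target stands also depends on its supply through intermediate and partner.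

The forecast gives 16.5%, 10%, 6.2% and 4%, a row that falls all the way, on the ground that target drains to side product “at a rate that grows with starting-material concentration”.

The simulation gives 16.3%, 10.6%, 6.00% and 3.24%, a row that falls all the way.

At the asked time, gamma holds side product against isomer of the product at 0.693, which is 0.447 of its doubled side ratio. Carried to eta, that factor gives 5.54, and eta reads 5.83. The time allowed is the main reason that gamma's target share stands at 16.3%: the share in gamma after 300 s is 6.52%.

(The rate constants are invented, and the outcome is calculated.)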